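**Strategy.** The pyranone ring (O1, C2–C6) is split into two three-atom halves. The C2–C3(Et)–C4 segment maps onto ethylmalonic acid. The C5=C6–O1 segment is the enol tautomer of a methyl ketone whose carbonyl carbon carries the all-syn C7–C9 triad. A single [3+3] annulation of a terminal enol silane with ethylmalonyl dichloride forms C4–C5 and O1–C2 and gives the complete heterocycle without touching a stereocentre. The precursor is the kinetic trimethylsilyl enol ether of a (3S,4R,5S)-hexan-2-one bearing a C8 TBS ether and an ortho-bromoaryl group. It is built by one Evans methylation and one Evans syn-aldol. Suzuki alkenylation and global desilylation finish the route.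

Key step: step 11

Remark: atom labels are O1 and C2–C6 for the pyranone and C7 (Me), C8 (OH), C9 (Me, aryl) for the side chain; the target is read as 7S,8R,9S with an E alkene, which is all-syn along the C6–C7–C8–C9–aryl zigzag; the five starting materials are assumed to be catalogue compounds.

**Step 1**
Reactants: 1 2-(2-bromo-4-methylphenyl)acetic acid; 2 (4S)-4-benzyl-1,3-oxazolidin-2-one
Product: 4 (4S)-4-benzyl-3-[2-(2-bromo-4-methylphenyl)acetyl]-1,3-oxazolidin-2-one, via mixed pivalic anhydride 3 (not isolated)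
Conditions: PivCl, Et3N, THF, −20 °C; then LiCl, 2, −20 °C → rt
Reagents that add atoms: none
Why: In this mixed-anhydride N-acylation of an oxazolidinone, the unhindered arylacetyl carbonyl of 3 should be attacked in preference to the pivaloyl carbonyl, and no stereocentre is formed.

**Step 2**
Reactants: 4 (4S)-4-benzyl-3-[2-(2-bromo-4-methylphenyl)acetyl]-1,3-oxazolidin-2-one
Product: 6 (4S)-4-benzyl-3-[(2S)-2-(2-bromo-4-methylphenyl)propanoyl]-1,3-oxazolidin-2-one, via sodium Z-enolate 5 (not isolated)
Conditions: NaN(SiMe3)2, THF, −78 °C; MeI, −78 → −40 °C; cold AcOH quench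
Reagents that add atoms: iodomethane, CI
Why: In this Evans asymmetric alkylation the sodium-chelated Z-enolate 5 is shielded on one face by the C4 benzyl group, so MeI should enter from the open face and set C9 as S, and the cold acidic quench protects the acidic benzylic centre from epimerisation.

**Step 3**
Reactants: 6 (4S)-4-benzyl-3-[(2S)-2-(2-bromo-4-methylphenyl)propanoyl]-1,3-oxazolidin-2-one
Product: 7 (2S)-2-(2-bromo-4-methylphenyl)propan-1-ol
Conditions: LiBH4, MeOH (1 equiv), Et2O, 0 °C
Reagents that add atoms: none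
Why: Reductive cleavage of an N-acyl oxazolidinone by borohydride takes place at the exocyclic imide carbonyl, releases the auxiliary for reuse and leaves C9 and the aryl bromide untouched.

**Step 4**
Reactants: 7 (2S)-2-(2-bromo-4-methylphenyl)propan-1-ol
Product: 8 (2S)-2-(2-bromo-4-methylphenyl)propanal
Conditions: Dess–Martin periodinane, CH2Cl2, 0 °C → rt; used crude at once
Reagents that add atoms: none
Why: The Dess–Martin oxidation needs no amine base and stops at the aldehyde, which makes it the mildest way to keep the enolisable benzylic C9 centre intact.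

**Step 5**
Reactants: 8 (2S)-2-(2-bromo-4-methylphenyl)propanal; 9 (4S)-4-benzyl-3-propanoyl-1,3-oxazolidin-2-one
Product: 12 (4S)-4-benzyl-3-[(2S,3R,4S)-4-(2-bromo-4-methylphenyl)-3-hydroxy-2-methylpentanoyl]-1,3-oxazolidin-2-one, via dibutylboron Z-enolate 10 (not isolated), via boron aldolate 11 (not isolated)
Conditions: 9, Bu2BOTf, Et3N, CH2Cl2, 0 °C; 8, −78 → 0 °C; H2O2, MeOH, pH 7 buffer, 0 °C
Reagents that add atoms: none
Why: In this Evans syn-aldol, Z-enolate 10 reacts through a Zimmerman–Traxler chair whose face is fixed by the (S)-benzyl auxiliary, which should give 7S,8R, and this sense matches Felkin–Anh attack on the (S)-α-aryl aldehyde (8,9-syn), so reagent and substrate control both favour the all-syn triad.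

**Step 6**
Reactants: 12 (4S)-4-benzyl-3-[(2S,3R,4S)-4-(2-bromo-4-methylphenyl)-3-hydroxy-2-methylpentanoyl]-1,3-oxazolidin-2-one
Product: 13 (2S,3R,4S)-4-(2-bromo-4-methylphenyl)-3-hydroxy-N-methoxy-N,2-dimethylpentanamide
Conditions: MeNHOMe·HCl, AlMe3, CH2Cl2, −10 °C → rt
Reagents that add atoms: N,O-dimethylhydroxylamine hydrochloride, CNOC.Cl
Why: In this Weinreb aminolysis with an aluminium amide, the free C8 hydroxyl binds aluminium and directs delivery to the exocyclic carbonyl, so the auxiliary should be displaced without epimerising C7.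

**Step 7**
Reactants: 13 (2S,3R,4S)-4-(2-bromo-4-methylphenyl)-3-hydroxy-N-methoxy-N,2-dimethylpentanamide
Product: 14 (2S,3R,4S)-4-(2-bromo-4-methylphenyl)-3-[(tert-butyldimethylsilyl)oxy]-N-methoxy-N,2-dimethylpentanamide
Conditions: TBSOTf, 2,6-lutidine, CH2Cl2, 0 °C
Reagents that add atoms: tert-butyldimethylsilyl triflate, CC(C)(C)[Si](C)(C)OS(=O)(=O)C(F)(F)F
Why: O-Silylation of a hindered secondary alcohol with a silyl triflate and a non-nucleophilic base is fast at 0 °C and leaves the Weinreb amide alone.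

**Step 8**
Reactants: 14 (2S,3R,4S)-4-(2-bromo-4-methylphenyl)-3-[(tert-butyldimethylsilyl)oxy]-N-methoxy-N,2-dimethylpentanamide
Product: 16 (3S,4R,5S)-5-(2-bromo-4-methylphenyl)-4-[(tert-butyldimethylsilyl)oxy]-3-methylhexan-2-one, via magnesium-chelated tetrahedral adduct 15 (not isolated)
Conditions: MeMgBr, THF, 0 °C → rt; aqueous quench
Reagents that add atoms: methylmagnesium bromide, C[Mg]Br
Why: In this Weinreb ketone synthesis, chelate 15 survives until the quench so only one methyl group is added, and MeMgBr does not exchange with the aryl bromide at this temperature.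

**Step 9**
Reactants: 16 (3S,4R,5S)-5-(2-bromo-4-methylphenyl)-4-[(tert-butyldimethylsilyl)oxy]-3-methylhexan-2-one
Product: 18 {[(3S,4R,5S)-5-(2-bromo-4-methylphenyl)-4-[(tert-butyldimethylsilyl)oxy]-3-methylhex-1-en-2-yl]oxy}trimethylsilane, via terminal lithium enolate 17 (not isolated)
Conditions: LiN(iPr)2, Me3SiCl (in situ quench), THF, −78 °C; pentane, filtration, no chromatography
Reagents that add atoms: chlorotrimethylsilane, C[Si](C)(C)Cl
Why: In this kinetic enolate silylation the bulky amide removes a proton from the open C5 methyl group much faster than the tertiary C7–H, and immediate trapping at −78 °C should fix the terminal isomer before equilibration or β-elimination of the C8 silyloxy group can start.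

**Step 10**
Reactants: 19 ethylmalonic acid
Product: 20 ethylmalonyl dichloride
Conditions: SOCl2 (neat), 50 °C; distillation under reduced pressure
Reagents that add atoms: thionyl chloride, O=S(Cl)Cl
Why: This is a standard acid chloride formation in which SOCl2 converts both carboxyl groups and the volatile product is purified by distillation.

**Step 11**
Reactants: 18 {[(3S,4R,5S)-5-(2-bromo-4-methylphenyl)-4-[(tert-butyldimethylsilyl)oxy]-3-methylhex-1-en-2-yl]oxy}trimethylsilane; 20 ethylmalonyl dichloride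
Product: 22 6-[(2S,3R,4S)-4-(2-bromo-4-methylphenyl)-3-[(tert-butyldimethylsilyl)oxy]pentan-2-yl]-3-ethyl-4-hydroxy-2H-pyran-2-one, via acyclic 3,5-dioxoacyl chloride 21 (not isolated)
Conditions: 20 (1.2 equiv), 2,6-di-tert-butyl-4-methylpyridine (1.2 equiv), Et2O, −78 → 0 °C
Reagents that add atoms: none
Why: The electron-rich C5 terminus of enol silane 18 attacks one acyl chloride of 20 and sheds Me3SiCl (C4–C5 bond) to give 21, whose C6 enol oxygen then acylates at the remaining acyl chloride (O1–C2 bond), and enolisation at C4 to the aromatic 4-hydroxy-2-pyranone drives the sequence forward. The reaction type is known: the [3+3] cyclocondensation of methyl ketone silyl enol ethers with malonyl dichlorides to give 6-substituted 4-hydroxy-2-pyranones. The single ring closes by a 6-exo-trig O-acylation (lactonisation) of an enol that holds oxygen and acyl chloride within reach. No stereocentre is created, and C7, C8 and C9 are only carried through; C7 is safe because nothing in the medium is basic enough to enolise the transient C6 ketone toward its tertiary side. Regiocontrol needs only the terminal enol silane fixed in step 9, since both acyl chlorides of 20 are equivalent and either order of bond formation puts ethyl on C3, where it also blocks a second annulation. The hindered pyridine binds the HCl released on ring closure, so the C8 TBS ether and unreacted enol silane are not exposed to acid.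

**Step 12**
Reactants: 22 6-[(2S,3R,4S)-4-(2-bromo-4-methylphenyl)-3-[(tert-butyldimethylsilyl)oxy]pentan-2-yl]-3-ethyl-4-hydroxy-2H-pyran-2-one; 23 (E)-3-[(tert-butyldimethylsilyl)oxy]prop-1-en-1-ylboronic acid pinacol ester
Product: 24 6-[(2S,3R,4S)-3-[(tert-butyldimethylsilyl)oxy]-4-{2-[(1E)-3-[(tert-butyldimethylsilyl)oxy]prop-1-en-1-yl]-4-methylphenyl}pentan-2-yl]-3-ethyl-4-hydroxy-2H-pyran-2-one
Conditions: Pd(OAc)2 (5 mol %), SPhos (10 mol %), K3PO4 (3.5 equiv), THF/H2O, 60 °C; acidify to pH 4
Reagents that add atoms: none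
Why: In this Suzuki–Miyaura coupling the electron-rich biaryl phosphine lets zerovalent palladium insert into the ortho-branched aryl bromide, the E-alkenyl boronate transfers with retention of geometry, and the extra K3PO4 holds the pyranone as its unreactive potassium salt.

**Step 13**
Reactants: 24 6-[(2S,3R,4S)-3-[(tert-butyldimethylsilyl)oxy]-4-{2-[(1E)-3-[(tert-butyldimethylsilyl)oxy]prop-1-en-1-yl]-4-methylphenyl}pentan-2-yl]-3-ethyl-4-hydroxy-2H-pyran-2-one
Product: 25 veramycin A
Conditions: HF·pyridine, pyridine, THF, 0 °C → rt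
Reagents that add atoms: none
Why: Fluoride-driven desilylation should remove the primary and the hindered secondary TBS ether together, and the pyridine buffer keeps the medium too weakly acidic to ionise the cinnamyl-type alcohol or disturb C7.

**Compound list**

| No. | Name | SMILES | Role |
|---|---|---|---|
| 1 | 2-(2-bromo-4-methylphenyl)acetic acid | Cc1ccc(CC(=O)O)c(Br)c1 | starting material |
| 2 | (4S)-4-benzyl-1,3-oxazolidin-2-one | O=C1N[C@@H](Cc2ccccc2)CO1 | starting material |
| 3 | 2-(2-bromo-4-methylphenyl)acetic pivalic anhydride | Cc1ccc(CC(=O)OC(=O)C(C)(C)C)c(Br)c1 | intermediate |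
| 4 | (4S)-4-benzyl-3-[2-(2-bromo-4-methylphenyl)acetyl]-1,3-oxazolidin-2-one | Cc1ccc(CC(=O)N2[C@@H](Cc3ccccc3)COC2=O)c(Br)c1 | intermediate |
| 5 | sodium Z-enolate of 4 | [Na+].Cc1ccc(/C=C(\[O-])N2[C@@H](Cc3ccccc3)COC2=O)c(Br)c1 | intermediate |
| 6 | (4S)-4-benzyl-3-[(2S)-2-(2-bromo-4-methylphenyl)propanoyl]-1,3-oxazolidin-2-one | C[C@H](C(=O)N1[C@@H](Cc2ccccc2)COC1=O)c1ccc(C)cc1Br | intermediate |
| 7 | (2S)-2-(2-bromo-4-methylphenyl)propan-1-ol | C[C@H](CO)c1ccc(C)cc1Br | intermediate |
| 8 | (2S)-2-(2-bromo-4-methylphenyl)propanal | C[C@H](C=O)c1ccc(C)cc1Br | intermediate |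
| 9 | (4S)-4-benzyl-3-propanoyl-1,3-oxazolidin-2-one | CCC(=O)N1[C@@H](Cc2ccccc2)COC1=O | starting material |
| 10 | dibutylboron Z-enolate of 9 | C/C=C(\OB(CCCC)CCCC)N1[C@@H](Cc2ccccc2)COC1=O | intermediate |
| 11 | O-dibutylboryl aldolate of 12 | O=C1OC[C@H](Cc2ccccc2)N1C(=O)[C@@H](C)[C@H](OB(CCCC)CCCC)[C@@H](C)c1ccc(C)cc1Br | intermediate |
| 12 | (4S)-4-benzyl-3-[(2S,3R,4S)-4-(2-bromo-4-methylphenyl)-3-hydroxy-2-methylpentanoyl]-1,3-oxazolidin-2-one | O=C1OC[C@H](Cc2ccccc2)N1C(=O)[C@@H](C)[C@H](O)[C@@H](C)c1ccc(C)cc1Br | intermediate |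
| 13 | (2S,3R,4S)-4-(2-bromo-4-methylphenyl)-3-hydroxy-N-methoxy-N,2-dimethylpentanamide | CON(C)C(=O)[C@@H](C)[C@H](O)[C@@H](C)c1ccc(C)cc1Br | intermediate |
| 14 | (2S,3R,4S)-4-(2-bromo-4-methylphenyl)-3-[(tert-butyldimethylsilyl)oxy]-N-methoxy-N,2-dimethylpentanamide | CON(C)C(=O)[C@@H](C)[C@H](O[Si](C)(C)C(C)(C)C)[C@@H](C)c1ccc(C)cc1Br | intermediate |
| 15 | bromomagnesium alkoxide of the tetrahedral MeMgBr adduct of 14 (hemiaminal carbon undefined) | CON(C)C(C)(O[Mg]Br)[C@@H](C)[C@H](O[Si](C)(C)C(C)(C)C)[C@@H](C)c1ccc(C)cc1Br | intermediate |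
| 16 | (3S,4R,5S)-5-(2-bromo-4-methylphenyl)-4-[(tert-butyldimethylsilyl)oxy]-3-methylhexan-2-one | CC(=O)[C@@H](C)[C@H](O[Si](C)(C)C(C)(C)C)[C@@H](C)c1ccc(C)cc1Br | intermediate |
| 17 | terminal lithium enolate of 16 | [Li+].C=C([O-])[C@@H](C)[C@H](O[Si](C)(C)C(C)(C)C)[C@@H](C)c1ccc(C)cc1Br | intermediate |
| 18 | {[(3S,4R,5S)-5-(2-bromo-4-methylphenyl)-4-[(tert-butyldimethylsilyl)oxy]-3-methylhex-1-en-2-yl]oxy}trimethylsilane | C=C(O[Si](C)(C)C)[C@@H](C)[C@H](O[Si](C)(C)C(C)(C)C)[C@@H](C)c1ccc(C)cc1Br | intermediate |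
| 19 | ethylmalonic acid | CCC(C(=O)O)C(=O)O | starting material |
| 20 | ethylmalonyl dichloride | CCC(C(=O)Cl)C(=O)Cl | intermediate |
| 21 | (6S,7R,8S)-8-(2-bromo-4-methylphenyl)-7-[(tert-butyldimethylsilyl)oxy]-2-ethyl-6-methyl-3,5-dioxononanoyl chloride (C2 undefined) | CCC(C(=O)Cl)C(=O)CC(=O)[C@@H](C)[C@H](O[Si](C)(C)C(C)(C)C)[C@@H](C)c1ccc(C)cc1Br | intermediate |
| 22 | 6-[(2S,3R,4S)-4-(2-bromo-4-methylphenyl)-3-[(tert-butyldimethylsilyl)oxy]pentan-2-yl]-3-ethyl-4-hydroxy-2H-pyran-2-one | CCc1c(O)cc([C@@H](C)[C@H](O[Si](C)(C)C(C)(C)C)[C@@H](C)c2ccc(C)cc2Br)oc1=O | intermediate |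
| 23 | (E)-3-[(tert-butyldimethylsilyl)oxy]prop-1-en-1-ylboronic acid pinacol ester | CC(C)(C)[Si](C)(C)OC/C=C/B1OC(C)(C)C(C)(C)O1 | starting material |
| 24 | 6-[(2S,3R,4S)-3-[(tert-butyldimethylsilyl)oxy]-4-{2-[(1E)-3-[(tert-butyldimethylsilyl)oxy]prop-1-en-1-yl]-4-methylphenyl}pentan-2-yl]-3-ethyl-4-hydroxy-2H-pyran-2-one | CCc1c(O)cc([C@@H](C)[C@H](O[Si](C)(C)C(C)(C)C)[C@@H](C)c2ccc(C)cc2/C=C/CO[Si](C)(C)C(C)(C)C)oc1=O | intermediate |
| 25 | veramycin A, 3-ethyl-4-hydroxy-6-[(2S,3R,4S)-3-hydroxy-4-{2-[(1E)-3-hydroxyprop-1-en-1-yl]-4-methylphenyl}pentan-2-yl]-2H-pyran-2-one | CCc1c(O)cc([C@@H](C)[C@H](O)[C@@H](C)c2ccc(C)cc2/C=C/CO)oc1=O | target |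

**Totals.** Total step count: 13. Longest linear sequence: 12 steps (steps 1–9 and 11–13, starting from 1).

**Steps most likely to fail**

**Step 11 (annulation).**
- What may go wrong: O-acylation, or acid-driven protodesilylation of the enol silane back to the ketone, may compete with C-acylation. The dichloride may self-condense. The C8 silyl ether may be lost, and the freed hydroxyl would then be acylated.
- Fallback: it sets out from Weinreb amide 14 and builds the ring from the other side.
- The dianion of commercial ethyl 2-ethylacetoacetate (LiN(iPr)2, 2.2 equiv, THF, −78 → 0 °C) is acylated at its terminal carbon by 14. This gives ethyl (6S,7R,8S)-8-(2-bromo-4-methylphenyl)-7-[(tert-butyldimethylsilyl)oxy]-2-ethyl-6-methyl-3,5-dioxononanoate F1.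
- DBU in warm toluene then lactonises F1 with loss of ethanol, and the sequence rejoins the route at 22. C5–C6 is formed in place of C4–C5, and steps 8–10 are not needed.

**Step 5 (aldol on the labile aldehyde from step 4).**
- What may go wrong: amine-promoted enolisation of the α-aryl aldehyde may erode C9 during the addition. Facial control at the aldehyde may also be incomplete and give the 8,9-anti series.
- Fallback: it sets out from aldehyde 8 and replaces the aldol with an amine-free allylboration.
- The (Z)-crotyldiisopinocampheylborane made from cis-2-butene, KOtBu, n-BuLi and (−)-Ipc2BOMe (BF3·OEt2, THF, −78 °C; NaOH/H2O2) should give (2S,3S,4R)-2-(2-bromo-4-methylphenyl)-4-methylhex-5-en-3-ol F2.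
- TBSOTf and 2,6-lutidine convert F2 into tert-butyl{[(2S,3S,4R)-2-(2-bromo-4-methylphenyl)-4-methylhex-5-en-3-yl]oxy}dimethylsilane F3.
- A Tsuji–Wacker oxidation (PdCl2, CuCl, O2, DMF/H2O), in which divalent palladium leaves the aryl bromide alone, turns the terminal alkene into the methyl ketone. The sequence rejoins the route at 16.

**Step 12 (Suzuki coupling).**
- What may go wrong: the acidic, chelating pyranone may slow the catalyst. The boronate may undergo protodeboronation faster than the hindered bromide couples. Warm aqueous base may open the lactone.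
- Fallback: it sets out from ketone 16 and moves the coupling ahead of the ring construction.
- The same Pd(OAc)2/SPhos/K3PO4 coupling of 16 with 23 gives (3S,4R,5S)-4-[(tert-butyldimethylsilyl)oxy]-5-{2-[(1E)-3-[(tert-butyldimethylsilyl)oxy]prop-1-en-1-yl]-4-methylphenyl}-3-methylhexan-2-one F4.
- Kinetic silylation as in step 9 gives the terminal trimethylsilyl enol ether of that ketone F5.
- Annulation of F5 with 20 under the buffered conditions of step 11 rejoins the route at 24.

**Further compounds**
F1 | step 11 | ethyl (6S,7R,8S)-8-(2-bromo-4-methylphenyl)-7-[(tert-butyldimethylsilyl)oxy]-2-ethyl-6-methyl-3,5-dioxononanoate | CCOC(=O)C(CC)C(=O)CC(=O)[C@@H](C)[C@H](O[Si](C)(C)C(C)(C)C)[C@@H](C)c1ccc(C)cc1Br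
F2 | step 5 | (2S,3S,4R)-2-(2-bromo-4-methylphenyl)-4-methylhex-5-en-3-ol | C=C[C@@H](C)[C@H](O)[C@@H](C)c1ccc(C)cc1Br
F3 | step 5 | tert-butyl{[(2S,3S,4R)-2-(2-bromo-4-methylphenyl)-4-methylhex-5-en-3-yl]oxy}dimethylsilane | C=C[C@@H](C)[C@H](O[Si](C)(C)C(C)(C)C)[C@@H](C)c1ccc(C)cc1Br
F4 | step 12 | (3S,4R,5S)-4-[(tert-butyldimethylsilyl)oxy]-5-{2-[(1E)-3-[(tert-butyldimethylsilyl)oxy]prop-1-en-1-yl]-4-methylphenyl}-3-methylhexan-2-one | CC(=O)[C@@H](C)[C@H](O[Si](C)(C)C(C)(C)C)[C@@H](C)c1ccc(C)cc1/C=C/CO[Si](C)(C)C(C)(C)C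
F5 | step 12 | terminal trimethylsilyl enol ether of F4 | C=C(O[Si](C)(C)C)[C@@H](C)[C@H](O[Si](C)(C)C(C)(C)C)[C@@H](C)c1ccc(C)cc1/C=C/CO[Si](C)(C)C(C)(C)C
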